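I began from a count that holds through a run if each Z that leaves takes one X with it: c_X is the charge of X less the Z gone, whatever that Z became. So each reading of Z also gives c_X.

| flask | Z | X | D | temperature | remark | time |
|---|---|---|---|---|---|---|
| dawn | 0.25 M | 0.30 M | 0.32 mM | 35 °C | the very flask that is asked about, followed so far |  |
| dusk | 0.25 M | 0.30 M | 0.64 mM | 35 °C | run made earlier |  |
| flask | 0.25 M | 0.300 M | 0.32 mM | 35 °C |  | 25 min |

- dawn (time / min: J / %, Z / %): 1.33: 43.4, 47.2; 4.00: 39.5, 44.4; 8.00: 34.6, 36.3; 10.0: 33.7, 37.8; 15.0: 30.5, 34.3; 20.0: 29.5, 34.1; 25.0: 26.8, 32.4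
- dusk (time / min: J / %, Z / %): 1.00: 46.5, 48.0; 2.50: 42.4, 42.4; 5.00: 37.9, 40.3; 8.00: 34.5, 37.6; 10.0: 31.7, 37.7; 15.0: 28.9, 34.2; 20.0: 28.6, 35.0

(each reading ± 1 percentage point)

- J, in percent of the Z first charged, at 25 min
- the remedy with the largest gain of J, or "none" below 2 percentage points (oak / larch / alder / elm / none)
- J present, in percent of the Z first charged, after oak
- J present, in percent of the Z first charged, after elm

- oak: at 25 min add D, 50.0% of the amount charged, then wait 25 min
- larch: at 25 min raise the temperature by 20 K, then wait 25 min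
- alder: change nothing and wait 25 min more
- elm: at 25 min add X, 100% of the amount charged, then wait 25 min

- the volume of additions can be left aside
- what was read earlier has a scatter of 1 percentage point, one standard deviation
- the earlier runs do not show what temperature does; that part of a forecast is a guess
- a reading or a percentage of J counts all its forms, free or not

Dawn, which is the flask asked about, and dusk look nearly the same, though dusk held twice the D. Both lose J and Z together, then slow down. I therefore tested a balance Z + X ⇌ J with the reaction quotient, Q = c_J/(c_Z·c_X). To avoid chasing single points, I replaced each curve by the mean of its last three readings. Dawn gave a mean Z of 33.6% and J of 28.9%. With 0.134 M of X, its Q was 6.43 L mol⁻¹. Dusk gave 6.00 L mol⁻¹. A catalyst moves no balance, so if D is one, the two quotients should agree, and as read they differed by 0.430 L mol⁻¹.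

I carried their mean, the read quotient Q 6.21 L mol⁻¹. With dawn's mean Z standing in for Z now, it gave J = 28.0%. Using either run's own Q instead moves this by 0.96 percentage points, against a scatter of 1 point. Q contains no D, so I expected no shift of the balance from oak, and since both runs stood at one temperature, it says nothing about larch.

The forecast gave 27.2% now, 25% after oak and 33% after elm, chose elm, and held that “Heating probably favours loss”.

The flask gave 27.0%, 26.2% after oak and 33.6% after elm. The best remedy was larch, gaining 26 points.

    Z + X ⇌ J (K = 6.00 L mol⁻¹, k = 11.0 L mol⁻¹ min⁻¹, Ea = 38.0 kJ mol⁻¹, ΔH = 29.0 kJ mol⁻¹)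
    2 D ⇌ E, settled at all times (K = 9000 L mol⁻¹, ΔH = −30.0 kJ mol⁻¹)
    J + D ⇌ G + D, rate k3*[D]*[J] forward; the back reaction follows from the equilibrium constant (k = 230 L mol⁻¹ min⁻¹, Ea = 53.0 kJ mol⁻¹)
    D + J ⇌ L (K = 2.30 L mol⁻¹, k = 2.10 L mol⁻¹ min⁻¹, Ea = 58.0 kJ mol⁻¹, ΔH = −60.0 kJ mol⁻¹)
    Z + X ⇌ G (K = 9.40 L mol⁻¹, k = 0.510 L mol⁻¹ min⁻¹, Ea = 75.0 kJ mol⁻¹, ΔH = −46.0 kJ mol⁻¹)
    (constants at 35 °C)

With the flask's Z of 33.6% and X of 44.6% of its charge, Q gives J = 27.9%. Z + X ⇌ J, by this step alone, relaxes with a half-life of 0.164 min at 25.0 min, shorter than the 9.4 min forward half-life of free J on its path to G with the other concentrations as charged. Meanwhile G rose from 33.3% to 39.5% between 12.5 min and 25.0 min.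

The neighbour charged with 0.062 M of Z held Z at 21.2% and X at 83.7% of its charge at 25.0 min, so Q gives J = 33.0%. The computed J there was 31.9%.

The earlier runs and the new flask come from a simulation for substances that don't exist; the scatter is artificial.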